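**Assumption:** the target has no stereocentre and no hindered axis, so it is achiral; "single enantiomer" is taken to mean the single constitution shown.

**Retrosynthetic overview**
- Target ⇐ one global acidolysis of a tridepside carrying three MOM ethers and one tert-butyl ester.
- Both depside links are cut at the aryl C–O bond (not the acyl C–O bond): aryl pinacol boronate + hindered benzoic acid, Cu/O2 (the proposed new step, used twice).
- Each boronate comes from sterically controlled Ir C–H borylation of a 6-methylsalicylate unit, which places the future depside oxygen at C4.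
- Ring A acid ⇐ coenzyme Q0: reduction, selective mono-MOM protection, triflation, Pd hydroxycarbonylation.
- No ring is built; all three arenes are bought intact (6-methylsalicylic acid twice, coenzyme Q0) and joined in the order C, then B, then A.

**Route**

Step 1
Reactants: 1 2-hydroxy-6-methylbenzoic acid (6-methylsalicylic acid)
Product: 2 methoxymethyl 2-(methoxymethoxy)-6-methylbenzoate
Conditions: NaH (2.5 equiv), MOMCl (2.5 equiv), THF/DMF 4:1, 0 °C → rt
Reagents that add atoms: chloromethyl methyl ether (MOMCl), COCCl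
Why: Williamson-type double O-alkylation of the carboxylate/phenoxide dianion; NaH breaks the salicylate hydrogen bond so both oxygens are alkylated.

Step 2
Reactants: 2 methoxymethyl 2-(methoxymethoxy)-6-methylbenzoate
Product: 3 2-(methoxymethoxy)-6-methylbenzoic acid
Conditions: LiOH·H2O (3 equiv), THF/MeOH/H2O, 50 °C; then 1 M HCl to pH 4 at 0 °C
Reagents that add atoms: water (delivered as LiOH/H2O), O
Why: Saponification; the acyloxymethyl (MOM) ester is an activated ester that hydroxide cleaves, while the aryl MOM ether is base-stable.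

Step 3
Reactants: 3 2-(methoxymethoxy)-6-methylbenzoic acid
Product: 4 tert-butyl 2-(methoxymethoxy)-6-methylbenzoate
Conditions: Me2NCH(OtBu)2 (4 equiv), toluene, 80 °C
Reagents that add atoms: N,N-dimethylformamide di-tert-butyl acetal, CN(C)C(OC(C)(C)C)OC(C)(C)C
Why: tert-Butyl esterification by O-alkylation of the carboxylate with the formamide acetal; the carbonyl carbon is not attacked, so the 2,6-disubstitution does not matter and the neutral medium spares the MOM ether.

Step 4
Reactants: 4 tert-butyl 2-(methoxymethoxy)-6-methylbenzoate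
Product: 5 tert-butyl 2-(methoxymethoxy)-6-methyl-4-(4,4,5,5-tetramethyl-1,3,2-dioxaborolan-2-yl)benzoate
Conditions: [Ir(OMe)(cod)]2 (1.5 mol%), dtbpy (3 mol%), B2pin2 (1.0 equiv), THF, 80 °C
Reagents that add atoms: bis(pinacolato)diboron, CC1(C)OB(OC1(C)C)B1OC(C)(C)C(C)(C)O1
Why: Iridium-catalysed sterically controlled aromatic C–H borylation; in this 1,2,3-trisubstituted ring C4–H is the only C–H without an ortho substituent.

Step 5
Reactants: 5 tert-butyl 2-(methoxymethoxy)-6-methyl-4-(4,4,5,5-tetramethyl-1,3,2-dioxaborolan-2-yl)benzoate (1.3 equiv); 3 2-(methoxymethoxy)-6-methylbenzoic acid (1.0 equiv)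
Product: 6 tert-butyl 2-(methoxymethoxy)-4-{[2-(methoxymethoxy)-6-methylbenzoyl]oxy}-6-methylbenzoate
Conditions: Cu(OTf)2 (20 mol%), pyridine (80 mol%), Et3N (2 equiv), 4 Å MS, O2 (1 atm), MeCN, 60 °C
Reagents that add atoms: none
Why: Proposed new method: Cu-catalysed aerobic Chan–Lam-type acyloxylation of an aryl pinacol boronate with a 2,6-disubstituted benzoic acid, making the depside link at the aryl C–O bond; the ammonium carboxylate of 3 binds Cu(II), its second oxygen bridges to boron and triggers B-to-Cu aryl transfer from the unhindered boronate 5, Cu(II)/O2 oxidation gives an aryl–Cu(III) carboxylate, and C–O reductive elimination releases the aryl ester, so the crowded carbonyl carbon of 3 is never attacked and the usual steric problem of depside acylation disappears; the closest known reaction type is the Chan–Lam oxidative O-arylation of carboxylic acids with arylboronic acids, not yet shown for pinacol boronates with ortho,ortho'-disubstituted salicylate-type acids or for depside assembly after C–H borylation.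

Step 6
Reactants: 6 tert-butyl 2-(methoxymethoxy)-4-{[2-(methoxymethoxy)-6-methylbenzoyl]oxy}-6-methylbenzoate
Product: 7 tert-butyl 2-(methoxymethoxy)-4-{[2-(methoxymethoxy)-6-methyl-4-(4,4,5,5-tetramethyl-1,3,2-dioxaborolan-2-yl)benzoyl]oxy}-6-methylbenzoate
Conditions: [Ir(OMe)(cod)]2 (2 mol%), dtbpy (4 mol%), B2pin2 (1.0 equiv), THF, 80 °C
Reagents that add atoms: bis(pinacolato)diboron, CC1(C)OB(OC1(C)C)B1OC(C)(C)C(C)(C)O1
Why: Second sterically controlled Ir C–H borylation; both C–H bonds of the inner ring are now flanked by two substituents, so only C4'–H of the new outer ring reacts.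

Step 7
Reactants: 8 2,3-dimethoxy-5-methyl-1,4-benzoquinone (coenzyme Q0)
Product: 9 2,3-dimethoxy-5-methylbenzene-1,4-diol
Conditions: H2 (1 atm), 10% Pd/C, EtOAc, rt; filtered under argon and used at once
Reagents that add atoms: none
Why: Catalytic hydrogenation of a quinone to its hydroquinone, which is quantitative and leaves the aryl methyl ethers untouched.

Step 8
Reactants: 9 2,3-dimethoxy-5-methylbenzene-1,4-diol
Product: 10 2,3-dimethoxy-4-(methoxymethoxy)-6-methylphenol
Conditions: MOMCl (1.0 equiv), iPr2NEt (1.2 equiv), CH2Cl2, −20 → 0 °C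
Reagents that add atoms: chloromethyl methyl ether (MOMCl), COCCl
Why: Regioselective mono-O-alkylation (MOM protection); the hydroxyl next to the ring C–H is less hindered and more acidic than the one flanked by OMe and CH3, and the regiochemistry is checked by an NOE between OCH2O and the aryl H.

Step 9
Reactants: 10 2,3-dimethoxy-4-(methoxymethoxy)-6-methylphenol
Product: 11 2,3-dimethoxy-4-(methoxymethoxy)-6-methylphenyl trifluoromethanesulfonate
Conditions: Tf2O (1.2 equiv), pyridine (3 equiv), CH2Cl2, −20 → 0 °C
Reagents that add atoms: trifluoromethanesulfonic anhydride, O=S(=O)(OS(=O)(=O)C(F)(F)F)C(F)(F)F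
Why: O-Sulfonylation of the remaining hindered phenol; the small, highly electrophilic N-triflylpyridinium triflates di-ortho-substituted phenols and the buffered medium keeps the MOM ether intact.

Step 10
Reactants: 11 2,3-dimethoxy-4-(methoxymethoxy)-6-methylphenyl trifluoromethanesulfonate
Product: 12 2,3-dimethoxy-4-(methoxymethoxy)-6-methylbenzoic acid
Conditions: Pd(OAc)2 (5 mol%), dppp (6 mol%), CO (1 atm), Et3N (3 equiv), H2O (10 equiv), DMF, 80 °C; work-up at pH 4
Reagents that add atoms: carbon monoxide, [C-]#[O+]; water, O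
Why: Palladium-catalysed hydroxycarbonylation of an aryl triflate (oxidative addition, CO insertion, hydrolysis of the acyl-palladium), which installs the carboxyl carbon exactly where the hindered hydroquinone oxygen stood.

Step 11
Reactants: 7 tert-butyl 2-(methoxymethoxy)-4-{[2-(methoxymethoxy)-6-methyl-4-(4,4,5,5-tetramethyl-1,3,2-dioxaborolan-2-yl)benzoyl]oxy}-6-methylbenzoate (1.0 equiv); 12 2,3-dimethoxy-4-(methoxymethoxy)-6-methylbenzoic acid (1.5 equiv)
Product: 13 tert-butyl 4-{[4-{[2,3-dimethoxy-4-(methoxymethoxy)-6-methylbenzoyl]oxy}-2-(methoxymethoxy)-6-methylbenzoyl]oxy}-2-(methoxymethoxy)-6-methylbenzoate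
Conditions: Cu(OTf)2 (20 mol%), pyridine (80 mol%), Et3N (2 equiv), 4 Å MS, O2 (1 atm), MeCN, 60 °C
Reagents that add atoms: none
Why: Proposed new method: second use of the Cu-catalysed aerobic acyloxylation of an aryl pinacol boronate, now with the doubly ortho-blocked acid 12 as the oxygen nucleophile; the carboxylate-bridged B-to-Cu transmetalation and C–O reductive elimination from aryl–Cu(III) carboxylate do not involve attack at the shielded carbonyl, and the existing aryl ester, MOM ethers and tert-butyl ester are inert to Cu/O2/amine; the closest known reaction type is again the Chan–Lam O-arylation of carboxylic acids with arylboronic acids.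

Step 12
Reactants: 13 tert-butyl 4-{[4-{[2,3-dimethoxy-4-(methoxymethoxy)-6-methylbenzoyl]oxy}-2-(methoxymethoxy)-6-methylbenzoyl]oxy}-2-(methoxymethoxy)-6-methylbenzoate
Product: 14 4-{[4-{[4-hydroxy-2,3-dimethoxy-6-methylbenzoyl]oxy}-2-hydroxy-6-methylbenzoyl]oxy}-2-hydroxy-6-methylbenzoic acid (target CNP0319613.0)
Conditions: TFA/CH2Cl2/H2O 10:10:1, 0.01 M, 0 °C → rt
Reagents that add atoms: none
Why: Global acidolysis (acetal hydrolysis of the three MOM ethers and E1 cleavage of the tert-butyl ester); the two aryl ester links are stable to TFA at room temperature and dilution limits side reactions of the released formaldehyde.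

**Compound list**

1 | 2-hydroxy-6-methylbenzoic acid | Cc1cccc(O)c1C(=O)O | starting material
2 | methoxymethyl 2-(methoxymethoxy)-6-methylbenzoate | COCOC(=O)c1c(C)cccc1OCOC | intermediate
3 | 2-(methoxymethoxy)-6-methylbenzoic acid | COCOc1cccc(C)c1C(=O)O | intermediate
4 | tert-butyl 2-(methoxymethoxy)-6-methylbenzoate | COCOc1cccc(C)c1C(=O)OC(C)(C)C | intermediate
5 | tert-butyl 2-(methoxymethoxy)-6-methyl-4-(4,4,5,5-tetramethyl-1,3,2-dioxaborolan-2-yl)benzoate | COCOc1cc(B2OC(C)(C)C(C)(C)O2)cc(C)c1C(=O)OC(C)(C)C | intermediate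
6 | tert-butyl 2-(methoxymethoxy)-4-{[2-(methoxymethoxy)-6-methylbenzoyl]oxy}-6-methylbenzoate | COCOc1cccc(C)c1C(=O)Oc1cc(C)c(C(=O)OC(C)(C)C)c(OCOC)c1 | intermediate
7 | tert-butyl 2-(methoxymethoxy)-4-{[2-(methoxymethoxy)-6-methyl-4-(4,4,5,5-tetramethyl-1,3,2-dioxaborolan-2-yl)benzoyl]oxy}-6-methylbenzoate | COCOc1cc(B2OC(C)(C)C(C)(C)O2)cc(C)c1C(=O)Oc1cc(C)c(C(=O)OC(C)(C)C)c(OCOC)c1 | intermediate
8 | 2,3-dimethoxy-5-methyl-1,4-benzoquinone (coenzyme Q0) | COC1=C(OC)C(=O)C(C)=CC1=O | starting material
9 | 2,3-dimethoxy-5-methylbenzene-1,4-diol | COc1c(O)cc(C)c(O)c1OC | intermediate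
10 | 2,3-dimethoxy-4-(methoxymethoxy)-6-methylphenol | COCOc1cc(C)c(O)c(OC)c1OC | intermediate
11 | 2,3-dimethoxy-4-(methoxymethoxy)-6-methylphenyl trifluoromethanesulfonate | COCOc1cc(C)c(OS(=O)(=O)C(F)(F)F)c(OC)c1OC | intermediate
12 | 2,3-dimethoxy-4-(methoxymethoxy)-6-methylbenzoic acid | COCOc1cc(C)c(C(=O)O)c(OC)c1OC | intermediate
13 | tert-butyl 4-{[4-{[2,3-dimethoxy-4-(methoxymethoxy)-6-methylbenzoyl]oxy}-2-(methoxymethoxy)-6-methylbenzoyl]oxy}-2-(methoxymethoxy)-6-methylbenzoate | COCOc1cc(C)c(C(=O)Oc2cc(C)c(C(=O)Oc3cc(C)c(C(=O)OC(C)(C)C)c(OCOC)c3)c(OCOC)c2)c(OC)c1OC | intermediate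
14 | 4-{[4-{[4-hydroxy-2,3-dimethoxy-6-methylbenzoyl]oxy}-2-hydroxy-6-methylbenzoyl]oxy}-2-hydroxy-6-methylbenzoic acid | COc1c(O)cc(C)c(C(=O)Oc2cc(C)c(C(=O)Oc3cc(C)c(C(=O)O)c(O)c3)c(O)c2)c1OC | target

**Totals**
Total step count: 12.
Longest linear sequence: 8 steps (1 → 2 → 3 → 4 → 5 → 6 → 7 → 13 → 14); the ring A branch (8 → 12) is 4 steps.

**Three steps most likely to fail, with fallbacks**

Step 5 (proposed new step). The pinacol boronate may transmetalate to copper too slowly, leaving protodeboronation or phenol formation as the main paths. The fallback uses known chemistry and turns the disconnection back to the acyl C–O bond. It sets out from 5, which is oxidised with Oxone in aqueous acetone at 0 °C to the phenol tert-butyl 4-hydroxy-2-(methoxymethoxy)-6-methylbenzoate F1. F1 is then esterified with acid 3 under Steglich conditions (DCC, DMAP, CH2Cl2, rt), and the sequence comes back to the route at 6.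

Step 10. Oxidative addition into the electron-rich, di-ortho-substituted triflate under CO may be sluggish. The fallback replaces carbonylation by C–C coupling and oxidative cleavage and sets out from 11. Suzuki–Miyaura coupling with potassium vinyltrifluoroborate (Pd(OAc)2/SPhos, K2CO3, THF/H2O, 80 °C) gives the styrene 1-ethenyl-2,3-dimethoxy-4-(methoxymethoxy)-6-methylbenzene F2. Lemieux–Johnson cleavage (cat. OsO4, NaIO4, 2,6-lutidine, dioxane/H2O) then gives 2,3-dimethoxy-4-(methoxymethoxy)-6-methylbenzaldehyde F3. Pinnick oxidation (NaClO2, NaH2PO4, 2-methyl-2-butene, tBuOH/H2O) of F3 comes back to the route at 12.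

Step 11 (proposed new step, second use). This is the most demanding case, with the most hindered acid and the most elaborate boronate. The fallback uses known chemistry and sets out from 7, which is oxidised with Oxone in aqueous acetone at 0 °C (neutral, so the existing depside ester survives) to the phenol tert-butyl 4-{[4-hydroxy-2-(methoxymethoxy)-6-methylbenzoyl]oxy}-2-(methoxymethoxy)-6-methylbenzoate F4. Only the para hydroxyl of F4 is free, and it is acylated with acid 12 under Steglich conditions (DCC, DMAP, CH2Cl2, rt), coming back to the route at 13.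

**Further compounds**

F1 | step 5 | tert-butyl 4-hydroxy-2-(methoxymethoxy)-6-methylbenzoate | COCOc1cc(O)cc(C)c1C(=O)OC(C)(C)C
F2 | step 10 | 1-ethenyl-2,3-dimethoxy-4-(methoxymethoxy)-6-methylbenzene | COCOc1cc(C)c(C=C)c(OC)c1OC
F3 | step 10 | 2,3-dimethoxy-4-(methoxymethoxy)-6-methylbenzaldehyde | COCOc1cc(C)c(C=O)c(OC)c1OC
F4 | step 11 | tert-butyl 4-{[4-hydroxy-2-(methoxymethoxy)-6-methylbenzoyl]oxy}-2-(methoxymethoxy)-6-methylbenzoate | COCOc1cc(O)cc(C)c1C(=O)Oc1cc(C)c(C(=O)OC(C)(C)C)c(OCOC)c1
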